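**Retrosynthetic overview**

1. Target ⇐ allylic 1,3-diol (primary-selective isobutyrylation) ⇐ 6-hydroxycyclohex-1-ene-1-carbaldehyde (Luche reduction); the ring CH2O carbon is carried at the aldehyde level and returned afterwards.
2. The only carbocycle is closed by an intramolecular Morita–Baylis–Hillman reaction of an acyclic (E)-hept-2-enedial that already carries the whole side chain (free tertiary alcohol, isobutyrate, skipped diene). The bond formed joins the ring carbinol carbon to the neighbouring ring sp2 carbon that bears the exocyclic carbon.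
3. Enabling feature: ring CH(OH), the adjacent ring sp2 carbon and its exocyclic CH2O carbon form a β-hydroxy-α-alkylidene carbonyl unit once that carbon is an aldehyde, the ring C=C being the enal C=C. The ring CH bearing the side chain lies 1,3 to the carbinol and relays its configuration through a chair.
4. Enedial ⇐ lactol (Wittig formyl-olefination, then oxidation). The side chain is joined by E-selective cross-metathesis with an (R)-vinyl carbinol ester made from (S)-2-methylglycidol.
5. Ring CH stereocentre ⇐ Rh/(R)-BINAP 1,4-addition of an isopropenyl boronate to 5,6-dihydro-2H-pyran-2-one; isopropenyl → penta-1,4-dien-2-yl by ene chlorination and Stille vinylation. Ring order: the temporary oxanone ring is bought and opened in step 8; the cyclohexene is formed in step 10.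

Key step: step 10

Remark: the ring CH stereocentre set in the first step keeps its spatial arrangement throughout. Its descriptor is R in the oxane (lactone, lactol) intermediates and S once the heterocycle is opened, only because substituent priorities change. The epoxide-derived carbinol centre likewise changes from S to R in the homologation step without any bond to it being touched.

Assumption: lactols are used as anomeric mixtures. The sense of induction of the proline/imidazole pair is taken over from the parent hept-2-enedial; should it prove opposite, the other proline enantiomer is the matched catalyst.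

**Route**

Step 1
Reactants: 1 5,6-dihydro-2H-pyran-2-one; 2 4,4,5,5-tetramethyl-2-(prop-1-en-2-yl)-1,3,2-dioxaborolane
Product: 3 (4R)-4-(prop-1-en-2-yl)oxan-2-one
Conditions: [RhCl(cod)]2 (2.5 mol %), (R)-BINAP (6 mol %), KOH (10 mol %), 2 (2.5 equiv), dioxane/H2O 10:1, 60 °C; dilute HCl work-up
Reagents that add atoms: none
Why: Hayashi–Miyaura 1,4-addition, in which the alkenyl–rhodium species formed by transmetalation adds across the lactone C=C and water protonates the enolate, the (R)-BINAP ligand selecting the alkene face so that the new ring CH centre should be R (sense taken from the established behaviour of cyclic enones and unsaturated δ-lactones with aryl- and alkenylboron reagents).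

Step 2
Reactants: 3 (4R)-4-(prop-1-en-2-yl)oxan-2-one
Product: 4 (4R)-4-(3-chloroprop-1-en-2-yl)oxan-2-one
Conditions: Ca(OCl)2, CO2 (dry ice), CH2Cl2/H2O, 0 °C
Reagents that add atoms: calcium hypochlorite, [Ca+2].[O-]Cl.[O-]Cl
Why: Ene-type allylic chlorination of a 1,1-disubstituted alkene by HOCl, in which chlorine goes to the terminal CH2 and a methyl hydrogen is lost, so the double bond shifts to give the 2-(chloromethyl)vinyl group without touching the lactone or the stereocentre.

Step 3
Reactants: 4 (4R)-4-(3-chloroprop-1-en-2-yl)oxan-2-one; 5 tributyl(ethenyl)stannane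
Product: 6 (4R)-4-(penta-1,4-dien-2-yl)oxan-2-one
Conditions: Pd2(dba)3 (2.5 mol %), P(2-furyl)3 (10 mol %), THF, 60 °C
Reagents that add atoms: none
Why: Stille coupling of an allylic chloride, in which oxidative addition gives a 2-substituted π-allyl unit with two equivalent termini, so only one skipped diene can form, under neutral conditions that spare the lactone.

Step 4
Reactants: 6 (4R)-4-(penta-1,4-dien-2-yl)oxan-2-one
Product: 7 (4R)-4-(penta-1,4-dien-2-yl)oxan-2-ol (both anomers)
Conditions: iBu2AlH (1.1 equiv), CH2Cl2, −78 °C; aqueous potassium sodium tartrate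
Reagents that add atoms: none
Why: Partial reduction of a lactone, where single hydride delivery at −78 °C stops at the hemiacetal oxidation level and the unactivated alkenes are inert; it is placed before the ester-bearing side chain arrives because iBu2AlH would not spare an isobutyrate.

Step 5
Reactants: 8 [(2S)-2-methyloxiran-2-yl]methanol ((S)-2-methylglycidol)
Product: 9 (2R)-2-methylbut-3-ene-1,2-diol
Conditions: Me3S+ I− (3.5 equiv), nBuLi (3.5 equiv), THF, −10 °C to rt
Reagents that add atoms: trimethylsulfonium iodide, C[S+](C)C.[I-]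
Why: One-carbon homologation of an epoxide to an allylic alcohol, in which dimethylsulfonium methylide opens the epoxide at its CH2 terminus and Me2S is then eliminated, so no bond to the quaternary centre is made or broken (the Payne rearrangement of this alkoxide is degenerate and cannot racemise it).

Step 6
Reactants: 9 (2R)-2-methylbut-3-ene-1,2-diol
Product: 10 (2R)-2-hydroxy-2-methylbut-3-en-1-yl 2-methylpropanoate
Conditions: iPrCOCl (1.05 equiv), pyridine, CH2Cl2, −20 to 0 °C
Reagents that add atoms: 2-methylpropanoyl chloride, CC(C)C(Cl)=O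
Why: Esterification of a primary/tertiary 1,2-diol should occur only at the unhindered primary hydroxyl, the tertiary alcohol being inert at this temperature.

Step 7
Reactants: 7 (4R)-4-(penta-1,4-dien-2-yl)oxan-2-ol; 10 (2R)-2-hydroxy-2-methylbut-3-en-1-yl 2-methylpropanoate
Product: 11 (2R,3E)-2-hydroxy-6-[(4R)-2-hydroxyoxan-4-yl]-2-methylhepta-3,6-dien-1-yl 2-methylpropanoate (both anomers)
Conditions: second-generation Hoveyda–Grubbs catalyst (5 mol %), 10 (3 equiv), 1,4-benzoquinone (10 mol %), CH2Cl2, 40 °C
Reagents that add atoms: none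
Why: Olefin cross-metathesis of the monosubstituted allyl terminus of 7 with the hindered vinyl carbinol 10, which should not homodimerise and whose quaternary allylic carbon enforces the E alkene, while the 1,1-disubstituted alkene stays out of the cycle and benzoquinone suppresses migration of the skipped diene.

Step 8
Reactants: 11 (2R,3E)-2-hydroxy-6-[(4R)-2-hydroxyoxan-4-yl]-2-methylhepta-3,6-dien-1-yl 2-methylpropanoate; 12 (triphenyl-λ5-phosphanylidene)acetaldehyde
Product: 13 (2R,3E,7S,9E)-2-hydroxy-7-(2-hydroxyethyl)-2-methyl-6-methylidene-11-oxoundeca-3,9-dien-1-yl 2-methylpropanoate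
Conditions: 12 (1.3 equiv), PhCO2H (cat.), toluene, 70 °C
Reagents that add atoms: none
Why: Wittig olefination of the lactol (reacting through its ring-opened form) with a stabilised ylide, which should give the E-enal and free the primary alcohol while leaving ester and tertiary alcohol alone.

Step 9
Reactants: 13 (2R,3E,7S,9E)-2-hydroxy-7-(2-hydroxyethyl)-2-methyl-6-methylidene-11-oxoundeca-3,9-dien-1-yl 2-methylpropanoate
Product: 14 (2R,3E,7S,9E)-2-hydroxy-2-methyl-6-methylidene-11-oxo-7-(2-oxoethyl)undeca-3,9-dien-1-yl 2-methylpropanoate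
Conditions: Dess–Martin periodinane, pyridine, CH2Cl2, 0 °C to rt; used directly
Reagents that add atoms: none
Why: Dess–Martin oxidation of the only oxidisable alcohol (the tertiary one cannot react) under buffered conditions that should not isomerise the enal or the skipped diene.

Step 10
Reactants: 14 (2R,3E,7S,9E)-2-hydroxy-2-methyl-6-methylidene-11-oxo-7-(2-oxoethyl)undeca-3,9-dien-1-yl 2-methylpropanoate
Product: 17 (2R,3E)-6-[(1S,5S)-4-formyl-5-hydroxycyclohex-3-en-1-yl]-2-hydroxy-2-methylhepta-3,6-dien-1-yl 2-methylpropanoate, via imidazolyl enamine 15 (not isolated), via cyclised aldol iminium 16 (not isolated)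
Conditions: D-proline (20 mol %), imidazole (20 mol %), MeCN (0.1 M), 0 °C
Reagents that add atoms: none
Why: D-Proline condenses with the enal of 14 and imidazole adds to the β-carbon of the activated enal to give enamine 15, whose α-carbon attacks the tethered saturated aldehyde (activated by the carboxylic acid) to give 16; E1cB loss of imidazole and hydrolysis then release enal 17 and both catalysts. This is an intramolecular Morita–Baylis–Hillman reaction under amino acid/imidazole dual catalysis, the reaction type established for the parent (E)-hept-2-enedial. The cyclohexene closes in a 6-(enolexo)-exo-trig mode through a chair-like transition state. The new carbinol centre rests on catalyst control reinforced by substrate control: D-proline is the enantiomer expected, from the sense of induction of the parent system with this catalyst pair, to give the (S)-carbinol, and the same diastereomer is favoured by the chair that keeps the dienyl side chain at the existing centre equatorial, so hydroxyl and side chain should end up cis. The step needs the enal to act as donor and the saturated aldehyde as acceptor, without intermolecular aldolisation: only the enal can be activated for imidazole addition, the alternative enamine of the saturated aldehyde could only close a cyclobutane, and six-membered closure is favoured at this dilution, while the tertiary alcohol, the isobutyrate and the skipped diene are inert to the neutral catalysts.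

Step 11
Reactants: 17 (2R,3E)-6-[(1S,5S)-4-formyl-5-hydroxycyclohex-3-en-1-yl]-2-hydroxy-2-methylhepta-3,6-dien-1-yl 2-methylpropanoate
Product: 18 (2R,3E)-2-hydroxy-6-[(1S,5S)-5-hydroxy-4-(hydroxymethyl)cyclohex-3-en-1-yl]-2-methylhepta-3,6-dien-1-yl 2-methylpropanoate
Conditions: NaBH4, CeCl3·7H2O, MeOH, −78 °C
Reagents that add atoms: none
Why: Luche reduction, in which the cerium-activated aldehyde is reduced 1,2 faster than any ester or alkene reacts and no stereocentre is created or touched.

Step 12
Reactants: 18 (2R,3E)-2-hydroxy-6-[(1S,5S)-5-hydroxy-4-(hydroxymethyl)cyclohex-3-en-1-yl]-2-methylhepta-3,6-dien-1-yl 2-methylpropanoate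
Product: 19 (2R,3E)-2-hydroxy-6-[(1S,5S)-5-hydroxy-4-{[(2-methylpropanoyl)oxy]methyl}cyclohex-3-en-1-yl]-2-methylhepta-3,6-dien-1-yl 2-methylpropanoate (CNP0599657.1)
Conditions: iPrCOCl (1.05 equiv), 2,4,6-collidine, CH2Cl2, −78 °C
Reagents that add atoms: 2-methylpropanoyl chloride, CC(C)C(Cl)=O
Why: Kinetic acylation of the primary allylic hydroxyl in the presence of the secondary allylic and tertiary hydroxyls, the selectivity resting on sterics at −78 °C with a hindered pyridine base and one equivalent of acyl chloride.

**Compound list**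

1 | 5,6-dihydro-2H-pyran-2-one | O=C1C=CCCO1 | starting material
2 | 4,4,5,5-tetramethyl-2-(prop-1-en-2-yl)-1,3,2-dioxaborolane (isopropenylboronic acid pinacol ester) | C=C(C)B1OC(C)(C)C(C)(C)O1 | starting material
3 | (4R)-4-(prop-1-en-2-yl)oxan-2-one | C=C(C)[C@H]1CC(=O)OCC1 | intermediate
4 | (4R)-4-(3-chloroprop-1-en-2-yl)oxan-2-one | C=C(CCl)[C@H]1CC(=O)OCC1 | intermediate
5 | tributyl(ethenyl)stannane | C=C[Sn](CCCC)(CCCC)CCCC | starting material
6 | (4R)-4-(penta-1,4-dien-2-yl)oxan-2-one | C=CCC(=C)[C@H]1CC(=O)OCC1 | intermediate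
7 | (4R)-4-(penta-1,4-dien-2-yl)oxan-2-ol, both anomers | C=CCC(=C)[C@H]1CC(O)OCC1 | intermediate
8 | [(2S)-2-methyloxiran-2-yl]methanol ((S)-2-methylglycidol) | C[C@]1(CO)CO1 | starting material
9 | (2R)-2-methylbut-3-ene-1,2-diol | C=C[C@@](C)(O)CO | intermediate
10 | (2R)-2-hydroxy-2-methylbut-3-en-1-yl 2-methylpropanoate | C=C[C@@](C)(O)COC(=O)C(C)C | intermediate
11 | (2R,3E)-2-hydroxy-6-[(4R)-2-hydroxyoxan-4-yl]-2-methylhepta-3,6-dien-1-yl 2-methylpropanoate, both anomers | C=C(C/C=C/[C@@](C)(O)COC(=O)C(C)C)[C@H]1CC(O)OCC1 | intermediate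
12 | (triphenyl-λ5-phosphanylidene)acetaldehyde | O=CC=P(c1ccccc1)(c1ccccc1)c1ccccc1 | starting material
13 | (2R,3E,7S,9E)-2-hydroxy-7-(2-hydroxyethyl)-2-methyl-6-methylidene-11-oxoundeca-3,9-dien-1-yl 2-methylpropanoate | C=C(C/C=C/[C@@](C)(O)COC(=O)C(C)C)[C@H](CCO)C/C=C/C=O | intermediate
14 | (2R,3E,7S,9E)-2-hydroxy-2-methyl-6-methylidene-11-oxo-7-(2-oxoethyl)undeca-3,9-dien-1-yl 2-methylpropanoate | C=C(C/C=C/[C@@](C)(O)COC(=O)C(C)C)[C@H](CC=O)C/C=C/C=O | intermediate
15 | D-proline enamine of the 3-(imidazol-1-yl) adduct of 14 (imidazole on the former enal β-carbon, mixture at that carbon; not isolated) | C=C(C/C=C/[C@@](C)(O)COC(=O)C(C)C)[C@H](CC=O)CC(n1ccnc1)/C=C/N1CCC[C@@H]1C(=O)O | intermediate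
16 | cyclised aldol adduct: D-proline iminium carboxylate of the 2-(imidazol-1-yl)-6-hydroxycyclohexanecarbaldehyde bearing the side chain at C4 (carbinol S, side-chain carbon S; not isolated) | C=C(C/C=C/[C@@](C)(O)COC(=O)C(C)C)[C@H]1CC(n2ccnc2)C(C=[N+]3CCC[C@@H]3C(=O)[O-])[C@@H](O)C1 | intermediate
17 | (2R,3E)-6-[(1S,5S)-4-formyl-5-hydroxycyclohex-3-en-1-yl]-2-hydroxy-2-methylhepta-3,6-dien-1-yl 2-methylpropanoate (hydroxyl cis to the side chain) | C=C(C/C=C/[C@@](C)(O)COC(=O)C(C)C)[C@H]1CC=C(C=O)[C@@H](O)C1 | intermediate
18 | (2R,3E)-2-hydroxy-6-[(1S,5S)-5-hydroxy-4-(hydroxymethyl)cyclohex-3-en-1-yl]-2-methylhepta-3,6-dien-1-yl 2-methylpropanoate | C=C(C/C=C/[C@@](C)(O)COC(=O)C(C)C)[C@H]1CC=C(CO)[C@@H](O)C1 | intermediate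
19 | (2R,3E)-2-hydroxy-6-[(1S,5S)-5-hydroxy-4-{[(2-methylpropanoyl)oxy]methyl}cyclohex-3-en-1-yl]-2-methylhepta-3,6-dien-1-yl 2-methylpropanoate | C=C(C/C=C/[C@@](C)(O)COC(=O)C(C)C)[C@H]1CC=C(COC(=O)C(C)C)[C@@H](O)C1 | target

**Step count**

Total steps: 12. Longest linear sequence: 10 steps (steps 1, 2, 3, 4, 7, 8, 9, 10, 11, 12); steps 5 and 6 build the side-chain olefin.

**Steps most likely to fail**

Step 10. Weak or mismatched facial control in the enamine–aldol event, together with retro-aldol equilibration, could erode the cis/trans ratio at the new carbinol centre. The fallback sets out from 17 (as a mixture of carbinol epimers) and comes back at 19. The mixture would be taken through steps 11 and 12, giving 19 together with its ring-carbinol epimer (2R,3E)-2-hydroxy-6-[(1S,5R)-5-hydroxy-4-{[(2-methylpropanoyl)oxy]methyl}cyclohex-3-en-1-yl]-2-methylhepta-3,6-dien-1-yl 2-methylpropanoate F1. Dess–Martin oxidation of the secondary allylic alcohol (the tertiary alcohol is inert) should converge both epimers on the enone (2R,3E)-2-hydroxy-2-methyl-6-[(1S)-4-{[(2-methylpropanoyl)oxy]methyl}-5-oxocyclohex-3-en-1-yl]hepta-3,6-dien-1-yl 2-methylpropanoate F2. Luche reduction (NaBH4, CeCl3·7H2O, MeOH, −78 °C) should then deliver hydride axially to the half-chair that keeps the side chain equatorial and give the pseudo-equatorial, cis alcohol 19, as in the reduction of 5-substituted 2-alkylcyclohex-2-en-1-ones to their cis allylic alcohols. The carbinol configuration is then set by substrate-controlled reduction and no longer in the C–C bond formation.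

Step 8. The freed primary hydroxyl could add to the new enal (oxa-Michael closure to a tetrahydropyran), and the product enal could be olefinated a second time. The fallback sets out from 11 and comes back at 14, so that the hydroxy-enal never exists. Lactol 11 would be olefinated with the ylide from (1,3-dioxolan-2-ylmethyl)triphenylphosphonium bromide and NaN(SiMe3)2 (3 equiv, THF, −78 to 0 °C) to give (2R,3E,7S)-10-(1,3-dioxolan-2-yl)-2-hydroxy-7-(2-hydroxyethyl)-2-methyl-6-methylidenedeca-3,9-dien-1-yl 2-methylpropanoate F3 as a 9E/9Z mixture. Dess–Martin oxidation of its primary alcohol would give (2R,3E,7S)-10-(1,3-dioxolan-2-yl)-2-hydroxy-2-methyl-6-methylidene-7-(2-oxoethyl)deca-3,9-dien-1-yl 2-methylpropanoate F4. Brief hydrolysis of the vinylogous acetal (oxalic acid, THF/H2O, 0 °C to rt) should unmask the enal with equilibration to the E isomer and give 14.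

Step 7. Slow turnover with the hindered vinyl carbinol, or ruthenium hydride migration of the skipped diene into conjugation, could lower the yield of 11. The fallback sets out from 10 and 4 and comes back at 11, replacing the metathesis by a π-allyl Suzuki–Miyaura union. Ester 10 would be ozonised (O3, CH2Cl2, −78 °C; PPh3) to (2S)-2-hydroxy-2-methyl-3-oxopropyl 2-methylpropanoate F5. Boron–Takai olefination (2-(dichloromethyl)-4,4,5,5-tetramethyl-1,3,2-dioxaborolane, CrCl2, LiI, THF, rt) would homologate it to (2R,3E)-2-hydroxy-2-methyl-4-(4,4,5,5-tetramethyl-1,3,2-dioxaborolan-2-yl)but-3-en-1-yl 2-methylpropanoate F6. Chloride 4 would be reduced with iBu2AlH (CH2Cl2, −78 °C) to (4R)-4-(3-chloroprop-1-en-2-yl)oxan-2-ol F7. Coupling of F7 with F6 (Pd(PPh3)4, CsF, THF, 60 °C) through the symmetrical 2-substituted π-allyl unit should give 11 with the E geometry fixed by the olefination.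

Further compounds
F1 | step 10 | (2R,3E)-2-hydroxy-6-[(1S,5R)-5-hydroxy-4-{[(2-methylpropanoyl)oxy]methyl}cyclohex-3-en-1-yl]-2-methylhepta-3,6-dien-1-yl 2-methylpropanoate | C=C(C/C=C/[C@@](C)(O)COC(=O)C(C)C)[C@H]1CC=C(COC(=O)C(C)C)[C@H](O)C1
F2 | step 10 | (2R,3E)-2-hydroxy-2-methyl-6-[(1S)-4-{[(2-methylpropanoyl)oxy]methyl}-5-oxocyclohex-3-en-1-yl]hepta-3,6-dien-1-yl 2-methylpropanoate | C=C(C/C=C/[C@@](C)(O)COC(=O)C(C)C)[C@H]1CC=C(COC(=O)C(C)C)C(=O)C1
F3 | step 8 | (2R,3E,7S)-10-(1,3-dioxolan-2-yl)-2-hydroxy-7-(2-hydroxyethyl)-2-methyl-6-methylidenedeca-3,9-dien-1-yl 2-methylpropanoate (9E/9Z mixture) | C=C(C/C=C/[C@@](C)(O)COC(=O)C(C)C)[C@H](CCO)CC=CC1OCCO1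
F4 | step 8 | (2R,3E,7S)-10-(1,3-dioxolan-2-yl)-2-hydroxy-2-methyl-6-methylidene-7-(2-oxoethyl)deca-3,9-dien-1-yl 2-methylpropanoate (9E/9Z mixture) | C=C(C/C=C/[C@@](C)(O)COC(=O)C(C)C)[C@H](CC=O)CC=CC1OCCO1
F5 | step 7 | (2S)-2-hydroxy-2-methyl-3-oxopropyl 2-methylpropanoate | O=C[C@@](C)(O)COC(=O)C(C)C
F6 | step 7 | (2R,3E)-2-hydroxy-2-methyl-4-(4,4,5,5-tetramethyl-1,3,2-dioxaborolan-2-yl)but-3-en-1-yl 2-methylpropanoate | CC1(C)OB(/C=C/[C@@](C)(O)COC(=O)C(C)C)OC1(C)C
F7 | step 7 | (4R)-4-(3-chloroprop-1-en-2-yl)oxan-2-ol | C=C(CCl)[C@H]1CC(O)OCC1
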